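**Retrosynthetic overview**
1. The target is reached by global desilylation of an enal made by Wittig two-carbon extension of a ring A aldehyde, which comes from a ring A nitrile.
2. Dioxane 1 (trans): the O–C7' bond is formed by copper-catalysed intramolecular O-arylation with retention; the C7'–C8' bond and both stereocentres come from an Evans syn glycolate aldol between the ring B aldehyde and an (aryloxy)acetyl oxazolidinone that carries ring A.
3. Ring C and C7'': hydride is delivered to the oxocarbenium ion of a C7'' hemiketal (cis); the C7''–ring C bond is made by Grignard addition to a ring B lactol, followed by oxidation.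
4. Key disconnection: the O–C8'' and O–C7'' bonds of dioxane 2 are formed by hetero-Diels–Alder addition of the o-quinone of methyl 3,4-dihydroxybenzoate to a chiral enamine of 3-silyloxypropanal. The strategy rests on ring B being a catechol diether whose oxygen para to C1 (the carbon carrying C7') is bonded to C7'' (bearing ring C) and whose oxygen meta to C1 is bonded to C8'' (bearing C9''H2OH). That is the pattern expected when an enamine β-carbon adds to the meta oxygen of a 4-acyl-o-quinone and the para phenoxide closes on the iminium carbon.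
5. Ring order: dioxane 2 on ring B (step 4), ring C attached and C7'' set (steps 6–8), dioxane 1 with ring A (steps 13–16), propenal last.

Key step: step 4

Locants: ring A carries the propenal, ring B is the middle arene, ring C the catechol. C7'/C8'/C9' belong to dioxane 1 (C7' carries ring B), C7''/C8''/C9'' to dioxane 2 (C7'' carries ring C). The target is (7'S,8'S) trans in dioxane 1 and (7''R,8''S) cis in dioxane 2.

Assumption: the amine is used as its (2S,5S) enantiomer, because a steric model of the E-enamine (attack on the β-carbon anti to the methyl group of the neighbouring pyrrolidine carbon) leads to the required (S) configuration at C8''.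

Abbreviations in names: TBDPS = tert-butyldiphenylsilyl, TIPS = triisopropylsilyl, TBS = tert-butyldimethylsilyl; ArC = 3,4-bis(TIPS-oxy)phenyl; ArB = (2R,3S)-2-ArC-3-[(TBDPS-oxy)methyl]-2,3-dihydro-1,4-benzodioxin-6-yl (rings B and C joined by the cis dioxane 2).

**Route**

Step 1
Reactants: 1 propane-1,3-diol
Product: 2 3-(TBDPS-oxy)propan-1-ol
Conditions: 1 (3 equiv), TBDPSCl (1 equiv), imidazole (1.2 equiv), THF, 0 °C → rt
Reagents that add atoms: tert-butyl(chloro)diphenylsilane, CC(C)(C)[Si](Cl)(c1ccccc1)c1ccccc1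
Why: Silylation of a primary alcohol, with the symmetrical diol in excess so that the mono-ether should dominate.

Step 2
Reactants: 2 3-(TBDPS-oxy)propan-1-ol
Product: 3 3-(TBDPS-oxy)propanal
Conditions: TEMPO (0.1 equiv), PhI(OAc)2 (1.1 equiv), CH2Cl2, rt
Reagents that add atoms: none
Why: TEMPO-catalysed oxoammonium oxidation of a primary alcohol stops at the aldehyde and is not basic, so the β-silyloxy group should not be eliminated.

Step 3
Reactants: 3 3-(TBDPS-oxy)propanal; 4 (2S,5S)-2,5-dimethylpyrrolidine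
Product: 5 (2S,5S)-1-[(E)-3-(TBDPS-oxy)prop-1-en-1-yl]-2,5-dimethylpyrrolidine
Conditions: 4 (1.05 equiv), 4 Å molecular sieves, Et2O, 0 °C → rt; filtered under argon, concentrated cold, used at once
Reagents that add atoms: none
Why: Condensation of an α-unbranched aldehyde with a secondary amine gives the conjugated E-enamine (the more stable geometry; the hindered amine should not go on to an aminal), and no stereocentre is formed.

Step 4
Reactants: 6 methyl 3,4-dihydroxybenzoate; 5 (2S,5S)-1-[(E)-3-(TBDPS-oxy)prop-1-en-1-yl]-2,5-dimethylpyrrolidine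
Product: 9 lactol methyl (3S)-3-[(TBDPS-oxy)methyl]-2-hydroxy-2,3-dihydro-1,4-benzodioxine-6-carboxylate (both C7'' anomers), via o-quinone 7 (not isolated), via aminal cycloadduct 8 (not isolated)
Conditions: 6, Ag2O (2.5 equiv), Na2SO4, CH2Cl2, −20 °C; cold filtration under argon onto 5 (1.2 equiv), CH2Cl2, −78 → −40 °C; then 1 M aq. citric acid, THF, 0 °C
Reagents that add atoms: water, O
Why: Proposed new method: the electron-poor quinone 7 serves as a 1,4-dioxadiene in an inverse-electron-demand hetero-Diels–Alder reaction with the electron-rich enamine 5; the addition should be asynchronous, the enamine β-carbon (C8'') bonding first to the quinone oxygen on C3 (meta to the ester) because the developing phenoxide on C4 is then conjugated with the para ester, after which that phenoxide closes on the iminium carbon (C7''). The closest known reaction type is the [4+2] cycloaddition of o-quinones with achiral enamines and enol ethers to 2-amino- and 2-alkoxy-1,4-benzodioxanes; the new element is control of absolute configuration by a chiral amine. Dioxane 2 closes as a six-membered ring in the [4+2] sense, the second bond forming by 6-exo-trig attack of the ring B oxygen on the C=N+ carbon, and ring B becomes aromatic again. The only stereocentre that is kept, C8'', is set by the amine: in the planar E-enamine the methyl group on the pyrrolidine carbon syn to the C=C bond covers one face of the β-carbon (the two N–C rotamers are identical by C2 symmetry), so the quinone oxygen should add to the open face, which for the (2S,5S)-amine gives (S)-C8''; the aminal centre C7'' does not matter, since cold aqueous acid hydrolyses it to the lactol and returns the amine. The step needs regioselectivity (secured by the ester), O- over C-attack on the quinone and survival of the allylic silyl ether (addressed by the pre-formed enamine, the absence of free oxidant and the low temperature), and a hydrolysis fast enough that the ring-opened iminium ion does not tautomerise at C8'' (cold buffered acid).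

Step 5
Reactants: 10 4-bromobenzene-1,2-diol
Product: 11 4-bromo-1,2-bis(TIPS-oxy)benzene
Conditions: TIPSCl (2.4 equiv), imidazole (5 equiv), DMF, 40 °C
Reagents that add atoms: chlorotri(propan-2-yl)silane, CC(C)[Si](Cl)(C(C)C)C(C)C
Why: Silylation of both phenols; TIPS aryl ethers are chosen because they should withstand the Grignard, Lewis-acid and carbonate-base steps and fall to fluoride at the end.

Step 6
Reactants: 9 lactol methyl (3S)-3-[(TBDPS-oxy)methyl]-2-hydroxy-2,3-dihydro-1,4-benzodioxine-6-carboxylate; 11 4-bromo-1,2-bis(TIPS-oxy)benzene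
Product: 13 methyl 3-{[(2S)-1-ArC-3-(TBDPS-oxy)-1-hydroxypropan-2-yl]oxy}-4-hydroxybenzoate (both C7'' epimers), via aryl Grignard reagent 12 (not isolated)
Conditions: 11 (2.6 equiv), Mg turnings, I2 (cat.), THF, 50 °C; then 9, THF, −78 → −20 °C; sat. aq. NH4Cl
Reagents that add atoms: none
Why: Grignard addition to the open hydroxy-aldehyde form of a lactol: the first equivalent deprotonates and opens the lactol, the para phenoxide so formed deactivates the ring B ester, and the second equivalent adds to the aldehyde; the C7'' epimer mixture is removed in step 7 and C8'' is not touched.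

Step 7
Reactants: 13 methyl 3-{[(2S)-1-ArC-3-(TBDPS-oxy)-1-hydroxypropan-2-yl]oxy}-4-hydroxybenzoate
Product: 15 hemiketal methyl (3S)-2-ArC-2-hydroxy-3-[(TBDPS-oxy)methyl]-2,3-dihydro-1,4-benzodioxine-6-carboxylate, via keto phenol 14 (not isolated)
Conditions: activated MnO2 (15 equiv), CH2Cl2, rt
Reagents that add atoms: none
Why: MnO2 oxidises the electron-rich benzylic alcohol to the aryl ketone under neutral conditions, and the ketone should close with the ortho phenol to the cyclic hemiketal, as α-(2-hydroxyphenoxy) ketones generally do.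

Step 8
Reactants: 15 hemiketal methyl (3S)-2-ArC-2-hydroxy-3-[(TBDPS-oxy)methyl]-2,3-dihydro-1,4-benzodioxine-6-carboxylate
Product: 16 methyl (2R,3S)-2-ArC-3-[(TBDPS-oxy)methyl]-2,3-dihydro-1,4-benzodioxine-6-carboxylate (cis dioxane 2)
Conditions: Et3SiH (4 equiv), BF3·OEt2 (2 equiv), CH2Cl2, −78 → −40 °C; cold sat. aq. NaHCO3
Reagents that add atoms: none
Why: Ionic hydrogenation of a cyclic hemiketal through its oxocarbenium ion: the silane should deliver hydride to C7'' anti to the pseudoaxial C8'' substituent, so that H is trans to CH2OTBDPS and ring C is cis, giving (7''R) under kinetic control at low temperature.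

Step 9
Reactants: 16 methyl (2R,3S)-2-ArC-3-[(TBDPS-oxy)methyl]-2,3-dihydro-1,4-benzodioxine-6-carboxylate
Product: 17 ArB-methanol
Conditions: i-Bu2AlH (2.5 equiv), CH2Cl2, −78 °C; aq. potassium sodium tartrate (KNaC4H4O6)
Reagents that add atoms: none
Why: Hydride reduction of the methyl ester to the benzylic alcohol; silyl ethers and both dioxane centres are inert to it.

Step 10
Reactants: 17 ArB-methanol
Product: 18 ArB-carbaldehyde
Conditions: activated MnO2 (10 equiv), CH2Cl2, rt
Reagents that add atoms: none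
Why: Selective oxidation of a benzylic alcohol to the aldehyde under neutral conditions, which leaves the acid-sensitive cis benzylic ether alone.

Step 11
Reactants: 19 (R)-4-benzyl-1,3-oxazolidin-2-one
Product: 20 (R)-4-benzyl-3-(2-bromoacetyl)-1,3-oxazolidin-2-one
Conditions: n-BuLi (1.0 equiv), THF, −78 °C; BrCH2COBr (1.1 equiv), −78 → 0 °C
Reagents that add atoms: bromoacetyl bromide, BrCC(Br)=O
Why: N-Acylation of the lithiated oxazolidinone by an acid bromide; the stereocentre of the auxiliary is not involved.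

Step 12
Reactants: 20 (R)-4-benzyl-3-(2-bromoacetyl)-1,3-oxazolidin-2-one; 21 4-hydroxy-3-iodobenzonitrile
Product: 22 4-{2-[(4R)-4-benzyl-2-oxo-1,3-oxazolidin-3-yl]-2-oxoethoxy}-3-iodobenzonitrile
Conditions: K2CO3 (1.5 equiv), acetone, rt
Reagents that add atoms: none
Why: Williamson O-alkylation (SN2) of the phenoxide by the α-bromo imide; attack at the imide carbonyl is unproductive because the phenoxide is the better leaving group.

Step 13
Reactants: 22 4-{2-[(4R)-4-benzyl-2-oxo-1,3-oxazolidin-3-yl]-2-oxoethoxy}-3-iodobenzonitrile; 18 ArB-carbaldehyde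
Product: 24 syn aldol adduct 4-{[(1S,2R)-1-ArB-3-[(4R)-4-benzyl-2-oxo-1,3-oxazolidin-3-yl]-1-hydroxy-3-oxopropan-2-yl]oxy}-3-iodobenzonitrile, via boron Z-enolate 23 (not isolated)
Conditions: 22 (1.3 equiv), Bu2BOTf (1.4 equiv), Et3N (1.6 equiv), CH2Cl2, −78 → 0 °C; 18, −78 → 0 °C; pH 7 phosphate buffer, MeOH, 30% H2O2, 0 °C
Reagents that add atoms: none
Why: Evans syn glycolate aldol: the Z boron enolate should react through a Zimmerman–Traxler chair on the face away from the benzyl group of the (R)-auxiliary, setting C7' and C8' in the syn relationship and absolute sense that become (7'S,8'S) of the trans dioxane.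

Step 14
Reactants: 24 syn aldol adduct
Product: 25 4-{[(1S,2S)-1-ArB-1,3-dihydroxypropan-2-yl]oxy}-3-iodobenzonitrile
Conditions: LiBH4 (2 equiv), MeOH (2 equiv), THF, 0 °C
Reagents that add atoms: none
Why: Reductive cleavage of the N-acyl oxazolidinone to the primary alcohol (C9') with release of the auxiliary; nitrile and aryl iodide are not reduced and no stereocentre is touched.

Step 15
Reactants: 25 4-{[(1S,2S)-1-ArB-1,3-dihydroxypropan-2-yl]oxy}-3-iodobenzonitrile
Product: 26 4-{[(1S,2S)-1-ArB-3-(TBS-oxy)-1-hydroxypropan-2-yl]oxy}-3-iodobenzonitrile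
Conditions: TBSCl (1.1 equiv), imidazole (2 equiv), CH2Cl2, 0 °C
Reagents that add atoms: tert-butyl(chloro)dimethylsilane, CC(C)(C)[Si](C)(C)Cl
Why: Selective silylation of the primary over the hindered secondary benzylic alcohol blocks C9'–OH, which would otherwise also close a six-membered ring in the next step.

Step 16
Reactants: 26 4-{[(1S,2S)-1-ArB-3-(TBS-oxy)-1-hydroxypropan-2-yl]oxy}-3-iodobenzonitrile
Product: 27 (2S,3S)-3-ArB-2-[(TBS-oxy)methyl]-2,3-dihydro-1,4-benzodioxine-6-carbonitrile (trans dioxane 1)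
Conditions: CuI (10 mol %), 3,4,7,8-tetramethyl-1,10-phenanthroline (20 mol %), Cs2CO3 (2 equiv), toluene, 80 °C
Reagents that add atoms: none
Why: Ullmann-type intramolecular O-arylation closes the six-membered ring on the aryl iodide; the alcohol C7'–O bond is not broken, so C7' is retained and the syn alcohol should give the trans dioxane with the oxygen meta to the nitrile on C7'.

Step 17
Reactants: 27 (2S,3S)-3-ArB-2-[(TBS-oxy)methyl]-2,3-dihydro-1,4-benzodioxine-6-carbonitrile
Product: 29 (2S,3S)-3-ArB-2-[(TBS-oxy)methyl]-2,3-dihydro-1,4-benzodioxine-6-carbaldehyde, via N-aluminio aldimine 28 (not isolated)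
Conditions: i-Bu2AlH (1.5 equiv), toluene, −78 °C; aq. potassium sodium tartrate (KNaC4H4O6), then 1 M aq. citric acid, 0 °C
Reagents that add atoms: water, O
Why: Single hydride addition to the nitrile gives the N-metallated aldimine, which is hydrolysed to the aldehyde on mild acidic work-up.

Step 18
Reactants: 29 (2S,3S)-3-ArB-2-[(TBS-oxy)methyl]-2,3-dihydro-1,4-benzodioxine-6-carbaldehyde
Product: 30 (E)-3-{(2S,3S)-3-ArB-2-[(TBS-oxy)methyl]-2,3-dihydro-1,4-benzodioxin-6-yl}prop-2-enal
Conditions: Ph3P=CHCHO (1.5 equiv), toluene, 80 °C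
Reagents that add atoms: (triphenylphosphoranylidene)acetaldehyde, O=CC=P(c1ccccc1)(c1ccccc1)c1ccccc1
Why: Wittig reaction of a stabilised formyl ylide with an aromatic aldehyde should give the E-enal directly.

Step 19
Reactants: 30 (E)-3-{(2S,3S)-3-ArB-2-[(TBS-oxy)methyl]-2,3-dihydro-1,4-benzodioxin-6-yl}prop-2-enal
Product: 31 target (E)-3-{(2S,3S)-3-[(2R,3S)-2-(3,4-dihydroxyphenyl)-3-(hydroxymethyl)-2,3-dihydro-1,4-benzodioxin-6-yl]-2-(hydroxymethyl)-2,3-dihydro-1,4-benzodioxin-6-yl}prop-2-enal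
Conditions: Bu4NF (8 equiv), AcOH (8 equiv), THF, 0 °C → rt, under argon
Reagents that add atoms: none
Why: Fluoride cleaves the two aryl TIPS ethers and the two primary alkyl silyl ethers in one operation; the acetic acid buffer keeps the catechol protonated so that the cis C7'' benzylic ether should not open through a quinone methide.

**Compound list**
1 | propane-1,3-diol | OCCCO | starting material
2 | 3-(TBDPS-oxy)propan-1-ol | OCCCO[Si](c1ccccc1)(c1ccccc1)C(C)(C)C | intermediate
3 | 3-(TBDPS-oxy)propanal | O=CCCO[Si](c1ccccc1)(c1ccccc1)C(C)(C)C | intermediate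
4 | (2S,5S)-2,5-dimethylpyrrolidine | C[C@H]1CC[C@H](C)N1 | starting material
5 | (2S,5S)-1-[(E)-3-(TBDPS-oxy)prop-1-en-1-yl]-2,5-dimethylpyrrolidine | C[C@H]1CC[C@H](C)N1/C=C/CO[Si](c1ccccc1)(c1ccccc1)C(C)(C)C | intermediate
6 | methyl 3,4-dihydroxybenzoate | COC(=O)c1ccc(O)c(O)c1 | starting material
7 | methyl 3,4-dioxocyclohexa-1,5-diene-1-carboxylate (o-quinone) | COC(=O)C1=CC(=O)C(=O)C=C1 | intermediate
8 | methyl (3S)-3-[(TBDPS-oxy)methyl]-2-[(2S,5S)-2,5-dimethylpyrrolidin-1-yl]-2,3-dihydro-1,4-benzodioxine-6-carboxylate (aminal, C2 unassigned) | COC(=O)c1ccc2c(c1)O[C@@H](CO[Si](c1ccccc1)(c1ccccc1)C(C)(C)C)C(N1[C@@H](C)CC[C@@H]1C)O2 | intermediate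
9 | methyl (3S)-3-[(TBDPS-oxy)methyl]-2-hydroxy-2,3-dihydro-1,4-benzodioxine-6-carboxylate (lactol) | COC(=O)c1ccc2c(c1)O[C@@H](CO[Si](c1ccccc1)(c1ccccc1)C(C)(C)C)C(O)O2 | intermediate
10 | 4-bromobenzene-1,2-diol | Oc1ccc(Br)cc1O | starting material
11 | 4-bromo-1,2-bis(TIPS-oxy)benzene | CC(C)[Si](Oc1ccc(Br)cc1O[Si](C(C)C)(C(C)C)C(C)C)(C(C)C)C(C)C | intermediate
12 | [3,4-bis(TIPS-oxy)phenyl]magnesium bromide | Br[Mg]c1ccc(O[Si](C(C)C)(C(C)C)C(C)C)c(O[Si](C(C)C)(C(C)C)C(C)C)c1 | intermediate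
13 | methyl 3-{[(2S)-1-ArC-3-(TBDPS-oxy)-1-hydroxypropan-2-yl]oxy}-4-hydroxybenzoate (C7'' epimers) | COC(=O)c1ccc(O)c(c1)O[C@@H](CO[Si](c1ccccc1)(c1ccccc1)C(C)(C)C)C(O)c1ccc(O[Si](C(C)C)(C(C)C)C(C)C)c(O[Si](C(C)C)(C(C)C)C(C)C)c1 | intermediate
14 | methyl 3-{[(2S)-1-ArC-3-(TBDPS-oxy)-1-oxopropan-2-yl]oxy}-4-hydroxybenzoate (keto phenol) | COC(=O)c1ccc(O)c(c1)O[C@@H](CO[Si](c1ccccc1)(c1ccccc1)C(C)(C)C)C(=O)c1ccc(O[Si](C(C)C)(C(C)C)C(C)C)c(O[Si](C(C)C)(C(C)C)C(C)C)c1 | intermediate
15 | methyl (3S)-2-ArC-2-hydroxy-3-[(TBDPS-oxy)methyl]-2,3-dihydro-1,4-benzodioxine-6-carboxylate (hemiketal) | COC(=O)c1ccc2c(c1)O[C@@H](CO[Si](c1ccccc1)(c1ccccc1)C(C)(C)C)C(O)(c1ccc(O[Si](C(C)C)(C(C)C)C(C)C)c(O[Si](C(C)C)(C(C)C)C(C)C)c1)O2 | intermediate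
16 | methyl (2R,3S)-2-ArC-3-[(TBDPS-oxy)methyl]-2,3-dihydro-1,4-benzodioxine-6-carboxylate | COC(=O)c1ccc2c(c1)O[C@@H](CO[Si](c1ccccc1)(c1ccccc1)C(C)(C)C)[C@@H](c1ccc(O[Si](C(C)C)(C(C)C)C(C)C)c(O[Si](C(C)C)(C(C)C)C(C)C)c1)O2 | intermediate
17 | ArB-methanol | OCc1ccc2c(c1)O[C@@H](CO[Si](c1ccccc1)(c1ccccc1)C(C)(C)C)[C@@H](c1ccc(O[Si](C(C)C)(C(C)C)C(C)C)c(O[Si](C(C)C)(C(C)C)C(C)C)c1)O2 | intermediate
18 | ArB-carbaldehyde | O=Cc1ccc2c(c1)O[C@@H](CO[Si](c1ccccc1)(c1ccccc1)C(C)(C)C)[C@@H](c1ccc(O[Si](C(C)C)(C(C)C)C(C)C)c(O[Si](C(C)C)(C(C)C)C(C)C)c1)O2 | intermediate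
19 | (R)-4-benzyl-1,3-oxazolidin-2-one | O=C1N[C@H](Cc2ccccc2)CO1 | starting material
20 | (R)-4-benzyl-3-(2-bromoacetyl)-1,3-oxazolidin-2-one | O=C(CBr)N1[C@H](Cc2ccccc2)COC1=O | intermediate
21 | 4-hydroxy-3-iodobenzonitrile | N#Cc1ccc(O)c(I)c1 | starting material
22 | 4-{2-[(4R)-4-benzyl-2-oxo-1,3-oxazolidin-3-yl]-2-oxoethoxy}-3-iodobenzonitrile | N#Cc1ccc(OCC(=O)N2[C@H](Cc3ccccc3)COC2=O)c(I)c1 | intermediate
23 | dibutylboron Z-enolate of 22 | N#Cc1ccc(O/C=C(\OB(CCCC)CCCC)N2[C@H](Cc3ccccc3)COC2=O)c(I)c1 | intermediate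
24 | syn aldol adduct (C7' S, C8' R as the imide) | N#Cc1ccc(O[C@@H](C(=O)N2[C@H](Cc3ccccc3)COC2=O)[C@@H](O)c2ccc3c(c2)O[C@@H](CO[Si](c2ccccc2)(c2ccccc2)C(C)(C)C)[C@@H](c2ccc(O[Si](C(C)C)(C(C)C)C(C)C)c(O[Si](C(C)C)(C(C)C)C(C)C)c2)O3)c(I)c1 | intermediate
25 | 4-{[(1S,2S)-1-ArB-1,3-dihydroxypropan-2-yl]oxy}-3-iodobenzonitrile | N#Cc1ccc(O[C@@H](CO)[C@@H](O)c2ccc3c(c2)O[C@@H](CO[Si](c2ccccc2)(c2ccccc2)C(C)(C)C)[C@@H](c2ccc(O[Si](C(C)C)(C(C)C)C(C)C)c(O[Si](C(C)C)(C(C)C)C(C)C)c2)O3)c(I)c1 | intermediate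
26 | 4-{[(1S,2S)-1-ArB-3-(TBS-oxy)-1-hydroxypropan-2-yl]oxy}-3-iodobenzonitrile | N#Cc1ccc(O[C@@H](CO[Si](C)(C)C(C)(C)C)[C@@H](O)c2ccc3c(c2)O[C@@H](CO[Si](c2ccccc2)(c2ccccc2)C(C)(C)C)[C@@H](c2ccc(O[Si](C(C)C)(C(C)C)C(C)C)c(O[Si](C(C)C)(C(C)C)C(C)C)c2)O3)c(I)c1 | intermediate
27 | (2S,3S)-3-ArB-2-[(TBS-oxy)methyl]-2,3-dihydro-1,4-benzodioxine-6-carbonitrile | N#Cc1ccc2c(c1)O[C@@H](c1ccc3c(c1)O[C@@H](CO[Si](c1ccccc1)(c1ccccc1)C(C)(C)C)[C@@H](c1ccc(O[Si](C(C)C)(C(C)C)C(C)C)c(O[Si](C(C)C)(C(C)C)C(C)C)c1)O3)[C@H](CO[Si](C)(C)C(C)(C)C)O2 | intermediate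
28 | N-(diisobutylalumanyl) aldimine of 29 | CC(C)C[Al](CC(C)C)N=Cc1ccc2c(c1)O[C@@H](c1ccc3c(c1)O[C@@H](CO[Si](c1ccccc1)(c1ccccc1)C(C)(C)C)[C@@H](c1ccc(O[Si](C(C)C)(C(C)C)C(C)C)c(O[Si](C(C)C)(C(C)C)C(C)C)c1)O3)[C@H](CO[Si](C)(C)C(C)(C)C)O2 | intermediate
29 | (2S,3S)-3-ArB-2-[(TBS-oxy)methyl]-2,3-dihydro-1,4-benzodioxine-6-carbaldehyde | O=Cc1ccc2c(c1)O[C@@H](c1ccc3c(c1)O[C@@H](CO[Si](c1ccccc1)(c1ccccc1)C(C)(C)C)[C@@H](c1ccc(O[Si](C(C)C)(C(C)C)C(C)C)c(O[Si](C(C)C)(C(C)C)C(C)C)c1)O3)[C@H](CO[Si](C)(C)C(C)(C)C)O2 | intermediate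
30 | (E)-3-{(2S,3S)-3-ArB-2-[(TBS-oxy)methyl]-2,3-dihydro-1,4-benzodioxin-6-yl}prop-2-enal | O=C/C=C/c1ccc2c(c1)O[C@@H](c1ccc3c(c1)O[C@@H](CO[Si](c1ccccc1)(c1ccccc1)C(C)(C)C)[C@@H](c1ccc(O[Si](C(C)C)(C(C)C)C(C)C)c(O[Si](C(C)C)(C(C)C)C(C)C)c1)O3)[C@H](CO[Si](C)(C)C(C)(C)C)O2 | intermediate
31 | (E)-3-{(2S,3S)-3-[(2R,3S)-2-(3,4-dihydroxyphenyl)-3-(hydroxymethyl)-2,3-dihydro-1,4-benzodioxin-6-yl]-2-(hydroxymethyl)-2,3-dihydro-1,4-benzodioxin-6-yl}prop-2-enal (CNP0302404.1) | O=C/C=C/c1ccc2c(c1)O[C@@H](c1ccc3c(c1)O[C@@H](CO)[C@@H](c1ccc(O)c(O)c1)O3)[C@H](CO)O2 | target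

**Step count**
Total: 19 steps. Longest linear sequence: 16 steps (steps 1–4, 6–10 and 13–19, from propane-1,3-diol); steps 5 and 11–12 are side branches.

**Steps most likely to fail**

1. Step 4 (the proposed new method). The enamine may add through carbon to C5 or C6 of the quinone ring instead of to oxygen. The quinone may dimerise before it is trapped. The enamine may lose silanolate to give an acrolein iminium ion. The facial selectivity may be low, or C8'' may be partly scrambled while the aminal is hydrolysed. The fallback uses known chiral-pool chemistry, sets out from 6 and comes back at 9. Compound 6 is benzylated at the more acidic 4-hydroxyl (BnBr, K2CO3, DMF) to methyl 4-(benzyloxy)-3-hydroxybenzoate F1. Commercial methyl (R)-2,3-dihydroxypropanoate is silylated at the primary hydroxyl (TBDPSCl, imidazole) to methyl (R)-3-(TBDPS-oxy)-2-hydroxypropanoate F2. Mitsunobu etherification of F1 with F2 (PPh3, DIAD, THF) should give, with inversion, the (S)-aryl ether diester F3. Hydrogenolysis (H2, Pd on carbon, EtOAc) frees the para phenol to give the phenol diester F4. Then i-Bu2AlH (2.2 equiv, CH2Cl2, −78 °C) should reduce only the α-aryloxy aliphatic ester, the benzoate being deactivated by the para aluminium phenoxide, and the resulting aldehyde closes to lactol 9 on work-up.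

2. Step 8. Hydride delivery to the oxocarbenium ion may not be face-selective, or the Lewis acid may ionise the benzylic C7''–O bond of the product, leading to drift toward the trans isomer or to reductive ring opening. The fallback sets out from 15 and comes back at 16. The keto-phenol tautomer of 15 is reduced with LiBH(s-Bu)3 (THF, −78 °C); Felkin–Anh control, with the aryloxy group anti to the incoming hydride, should favour the syn (7''S,8''S) alcohol F5, which is separated from its epimer. Intramolecular Mitsunobu etherification (PPh3, DIAD, THF, 0 °C) then lets the ring B phenol displace the activated benzylic hydroxyl with inversion to give cis 16.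

3. Step 6. The transient α-aryloxy aldehyde may enolise under the basic Grignard reagent, causing epimerisation at C8'' or β-elimination of silanolate, or the reagent may attack the ester before the lactol has opened. The fallback sets out from 9 and comes back at 15. Lactol 9 is oxidised (TEMPO cat., PhI(OAc)2, CH2Cl2) to the lactone F6. As an aryl ester, F6 is opened by MeNH(OMe)·HCl and i-Pr2NEt (CH2Cl2, rt) to the N-methoxy-N-methylamide phenol F7. Grignard reagent 12 (2.2 equiv, THF, −78 → 0 °C) should add once to give a chelated tetrahedral intermediate, and work-up releases keto phenol 14, which closes to 15; the aldehyde stage and step 7 are bypassed.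

**Further compounds**
F1 | step 4 | methyl 4-(benzyloxy)-3-hydroxybenzoate | COC(=O)c1ccc(OCc2ccccc2)c(O)c1
F2 | step 4 | methyl (R)-3-(tert-butyldiphenylsilyloxy)-2-hydroxypropanoate | COC(=O)[C@H](O)CO[Si](c1ccccc1)(c1ccccc1)C(C)(C)C
F3 | step 4 | methyl 4-(benzyloxy)-3-{[(2S)-3-(tert-butyldiphenylsilyloxy)-1-methoxy-1-oxopropan-2-yl]oxy}benzoate | COC(=O)c1ccc(OCc2ccccc2)c(c1)O[C@@H](CO[Si](c1ccccc1)(c1ccccc1)C(C)(C)C)C(=O)OC
F4 | step 4 | methyl 4-hydroxy-3-{[(2S)-3-(tert-butyldiphenylsilyloxy)-1-methoxy-1-oxopropan-2-yl]oxy}benzoate | COC(=O)c1ccc(O)c(c1)O[C@@H](CO[Si](c1ccccc1)(c1ccccc1)C(C)(C)C)C(=O)OC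
F5 | step 8 | methyl 3-{[(1S,2S)-1-[3,4-bis(triisopropylsilyloxy)phenyl]-3-(tert-butyldiphenylsilyloxy)-1-hydroxypropan-2-yl]oxy}-4-hydroxybenzoate | COC(=O)c1ccc(O)c(c1)O[C@@H](CO[Si](c1ccccc1)(c1ccccc1)C(C)(C)C)[C@@H](O)c1ccc(O[Si](C(C)C)(C(C)C)C(C)C)c(O[Si](C(C)C)(C(C)C)C(C)C)c1
F6 | step 6 | methyl (3S)-3-[(tert-butyldiphenylsilyloxy)methyl]-2-oxo-2,3-dihydro-1,4-benzodioxine-6-carboxylate | COC(=O)c1ccc2c(c1)O[C@@H](CO[Si](c1ccccc1)(c1ccccc1)C(C)(C)C)C(=O)O2
F7 | step 6 | methyl 3-{[(2S)-3-(tert-butyldiphenylsilyloxy)-1-[methoxy(methyl)amino]-1-oxopropan-2-yl]oxy}-4-hydroxybenzoate | COC(=O)c1ccc(O)c(c1)O[C@@H](CO[Si](c1ccccc1)(c1ccccc1)C(C)(C)C)C(=O)N(C)OC
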